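Late in Saturday's run, which is the asked flask followed to 3.00 min, both products read higher than at 1.50 min, and that late pace carries the ledger below.

common to all: left-handed substrate 0.25 M; right-handed substrate 0.25 M

|  | partner | remark | time |
|---|---|---|---|
| Saturday's | 3 equiv | the very flask that is asked about, followed so far |  |
| flask | 3.00 equiv |  | 15 min |

Saturday's run (percent of the left-handed substrate and right-handed substrate together charged)

| time / min | left-handed product / % | right-handed product / % |
|---|---|---|
| 0.417 | 7.9 | 4.3 |
| 0.833 | 11.3 | 6.3 |
| 1.33 | 13.7 | 8.3 |
| 1.50 | 13.4 | 8.4 |
| 2.00 | 15.9 | 10.7 |
| 2.50 | 17.4 | 12.8 |
| 3.00 | 18.3 | 12.4 |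

(scatter of a reading: 0.5 percentage points)

- partner is single-handed; left-handed substrate and right-handed substrate are mirror images of each other, charged as a racemate, each of them at the stated concentration
- an excess is the difference of the two amounts in percent of their sum
- an excess is below zero if the other one leads
- the handed part of partner does not stay in what it makes, so the products of the two hands are mirror images too

- excess of left-handed product over right-handed product in the product at 20 s
- excess of left-handed product over right-handed product in the product at 15 min
- part of the left-handed substrate and right-handed substrate charged together that has reacted at 15 min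

Partner stands at 1.50 equiv on the two substrates together, so they are the limiting reagent, and each of their moles is entered as substrate left or as product. Let the depth D be the logarithm of substrate charged over substrate left, hands pooled; a first-order loss raises D evenly. First entry: at 3.00 min the readings put 30.7% in product, so D = 0.367. Second entry: from 1.50 min to 3.00 min D grew at a read pace of 0.0805 min⁻¹, less than the 0.312 min⁻¹ read up to the first reading. The reckoning made here holds it to 15 min, which closes the books at 0.444 of depth per equivalent of partner, d, and so at 73.6% reacted.

The forecast differs on the part reacted. On the ground “This suggests a reversible reaction.”, it gives an excess of left-handed product of 30% at 20 s and 0% at 15 min, and a plateau at 37% reacted (33% to 43%).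

The flask gives excesses of 29.0% at 20 s and 2.92% at 15 min, with 65.7% reacted, which makes d 0.357, less than the reckoned 0.444.

    partner + left-handed substrate → left-handed product (k = 0.0130 L mol⁻¹ s⁻¹)
    partner + right-handed substrate → right-handed product (k = 0.00680 L mol⁻¹ s⁻¹)
    left-handed substrate ⇌ right-handed substrate (k = 0.190 s⁻¹)
    partner → decomposed reagent (k = 3.70 × 10⁻⁴ s⁻¹)
    partner ⇌ dormant form (K = 3.50, k = 0.0270 s⁻¹)
    left-handed product ⇌ right-handed product (k = 0.00290 s⁻¹)

At 1.50 min the flask's partner stood at 19.3% of its charge beside 0.478 M of dormant form, and the step to left-handed product had 36% of its turnover up to 15 min behind it. Up to 15 min both substrates went on reacting in the flask, with partner at 10.8% of its charge and dormant form down to 0.301 M at the end. In the neighbouring flask with 1.80 equiv of partner, other charges and time held, this d, taken as depth per equivalent, gives a depth of 0.643, hence 47.4% reacted. The simulation of that flask gives 45.5%.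

(Readings and results stem from a simulated flask for an exercise, noise included.)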